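Prenyl stands for 3-methylbut-2-enyl throughout. The target is compound 16.

## Analysis of the target

The target 16 is a 1,3'-biindole: two indole units joined by a single bond between N1' of one indole and C3 of the other, whose own nitrogen N1 stays free. Each indole carries a prenyl group at C6 (C6 and C6'). There is no stereocenter, the alkenes end in two identical methyl groups, and the N1'–C3 axis is not hindered enough to be configurationally stable, so the problem is one of regiochemistry and chemoselectivity only. The sensitive groups are the two electron-rich trisubstituted alkenes (acid, electrophilic oxidants and hydrogenation are excluded), the free N–H, and the oxidisable, electron-rich 3-(azol-1-yl)indole unit. The synthesis is hard for three reasons. The N1'–C3 bond joins a nitrogen nucleophile to the carbon of an indole that is itself nucleophilic. C6 is a position that electrophilic substitution of an indole does not reach. The two nitrogen atoms must be told apart. The strategy rests on two mappings. The unit N1–C2–C3 with N1' on C3 is the azavinyl carbene latent in the 4-(indol-1-yl)-1-sulfonyl-1,2,3-triazole 8 (triazole N1, C5 and C4 become N1, C2 and C3). The six carbons C3a, C4, C5, C6, C7 and C7a with prenyl on C6 are the ring of 3-prenylanisole 11 in its Birch-reduced form 12, whose oxygen-bearing enol ether carbon becomes C7a and whose other enol ether carbon becomes C3a.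

## Retrosynthetic reasoning

**16 from 15 (N1–S).** The last bond cut is the one between N1 and sulfur. The sulfonyl group is what remains of the carbene precursor, so it must sit on N1 when the ring is made and is taken off at the very end. The forward step has to cleave N–S by electron transfer without touching two trisubstituted alkenes, which rules out hydrogenolysis and strong acid.

**15 from 14 (C4–H and C7–H).** Two hydrogens are put back on C4 and C7. The benzo ring of the NH-indole becomes a cyclohexa-1,4-diene fused to the pyrrole, and this is what allows a non-aromatic enol ether to supply the six carbons. The forward reaction is a dehydrogenation driven by aromatisation, so a weak hydride acceptor suffices and the prenyl groups are not at risk.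

**14 from 8 and 12 (C3–C3a and N1–C7a, through 13).** These two bonds tie the N1–C2–C3 unit to the carbocycle. The cut is made here and not at N1'–C3 because that bond would have to be forged between two electron-rich indoles with the wrong polarity at C3. In 8 the same bond is already present as an ordinary N–C(sp2) bond on a triazole. The cut divides the target into two halves of nearly equal size, each with one prenyl group. In the forward sense a dirhodium carboxylate must turn 8 into an electrophilic carbene that carries N1' on the carbene carbon. The enol ether carbon C2 of 12 must attack that carbon, and the sulfonamide nitrogen must close on C1 of 12. The methoxy group then leaves together with the hydrogen on C3a of aminal 13. One ring, two skeletal bonds and the whole carbon–nitrogen framework are gained in one operation.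

**8 from 6 and 7 (triazole N1–C5 and N3–C4).** The triazole is opened by a retro-cycloaddition into the terminal N-ethynylindole 6 and the sulfonyl azide 7. The forward copper-catalysed cycloaddition must place the sulfonyl group on N1 and the indolyl group on C4, which is the normal regiochemistry of the copper acetylide pathway.

**6 from 5, and 5 from 3 and 4 (N1'–C(sp)).** The ethynyl group is traced to its silyl-capped form 5, and the N–C(sp) bond of 5 is cut to the N–H indole 3 and the bromoalkyne 4. The silyl cap is there because a terminal bromoalkyne would not survive the coupling. The forward steps are a copper-catalysed N-alkynylation and a fluoride desilylation.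

**3 from 1 and 2 (C6'–CH2).** The prenyl group on the N-linked indole is cut at the aryl–CH2 bond, which leads to the bromoindole 1 and the allylboronate 2. The forward cross-coupling must deliver the allyl fragment through its primary carbon and must tolerate the free N–H.

**12 from 11 (four ring C–H bonds).** The skipped diene is the dissolving-metal reduction product of the anisole 11. The forward reduction must leave both donor substituents on the two remaining double bonds and must spare the side-chain alkene.

**11 from 9 and 10 (aryl–CH2).** The second prenyl group is cut in the same place as the first, which gives the aryl Grignard reagent 9 and the allyl bromide 10. Here there is no acidic hydrogen, so the cheapest carbon nucleophile can be used.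

## Alternatives that were turned down

**Alternative 1:** The bonds N1'–C3 and N1'–C2' are cut, which unravels the N-linked indole into 2-ethynyl-5-prenylaniline A3 and the C3 ketone 1-acetyl-6-prenylindolin-3-one A2. In the forward sense one trivalent gold salt would catalyse two events in the same flask. The aniline nitrogen condenses with the ketone (C3–N1', loss of water), and the same nitrogen then adds to the alkyne (N1'–C2', 5-endo-dig). This gives the N-acetyl biindole A1, one deacetylation away from 16.

- For: both rings are made at the aromatic oxidation level, so no dehydrogenation is needed. An acetyl group comes off under milder conditions than a tosyl group, and no azide is handled. On redox economy and on the mildness of the end game this plan is stronger than the chosen one.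
- Against: the order of the two events is not under control. A3 is itself a substrate for gold-catalysed cycloisomerisation, and the ketone of A2 is a weakly electrophilic vinylogous amide. If the alkyne is hydroaminated first, the product is 6-prenylindole 3, whose nitrogen can no longer condense. A2 is enolisable, self-condensing and air-sensitive. Both A2 and A3 need a prenyl group on a benzene ring that already carries other functional groups, and a Lewis-acidic metal would meet a terminal alkyne and two prenyl alkenes at once.
- Comparison: the step count is about the same, nine to ten. The chosen plan offers in exchange a bond-forming order that the mechanism dictates (carbene attack first, ring closure second), and prenylation on two simple aryl electrophiles.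

**Alternative 2:** The benzo ring of the N-linked indole is taken apart at C3a'–C4' and, through a retro-Stobbe step, at the carbon that becomes C7'. This leaves a pyrrole already bound to C3 of the other indole. Forward, the half-ester A5 is heated with a carboxylic anhydride and its sodium salt. The mixed anhydride gives a dienylketene, which undergoes a six-electron electrocyclisation onto pyrrole C3. Tautomerisation and O-acetylation give the 4-acetoxyindole-6-carboxylate A4.

- For: the key step is old, cheap, scalable, free of transition metals and regiochemically unambiguous. On robustness of the key step it is stronger than a carbene annulation on untried partners.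
- Against: A4 carries an acetoxy group at C4' that the target lacks and an ester at C6' where the prenyl group belongs. Removing the oxygen takes about three steps (hydrolysis, triflation, reduction). Turning the ester into prenyl takes about three more (reduction, activation, coupling with an isobutenyl nucleophile). Detosylation follows, so about seven steps come after the key step, against two here. A5 also presupposes the N1'–C3 bond, made earlier by N-arylation of a pyrrole, so the unusual bond of the target is only pushed back.
- Comparison: the total would be about fifteen steps. The chosen plan forms the ring with the correct substituents and nothing to remove but the sulfonyl group.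

**Alternative 3:** The bonds C3a'–C7a' and C4'–C5' are cut and two nitrogen atoms are put back, which leads to the aminopyridazine A7. Its but-3-ynyl chain on N1' reaches across to the diazine. Forward, heat makes the alkyne add across C3 and C6 of the pyridazine (intramolecular inverse-electron-demand Diels–Alder reaction), and the adduct expels its two nitrogen atoms as gas. This gives the indoline A6, which needs dehydrogenation to the N-tosyl biindole 15 and then detosylation.

- For: one thermal step without any reagent closes two rings and forms two C–C bonds. It is made irreversible by gas loss, and the prenyl position is fixed by the substitution of the pyridazine. The end game is as short as the chosen one, and on simplicity of the key step it is at least equal.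
- Against: an amino-substituted pyridazine is an electron-rich azadiene and a terminal alkyne is an unactivated dienophile. Such cases need long heating near or above 200 °C, where two prenyl groups and an electron-rich 3-aminoindole are at risk. The real cost is A7. Its nitrogen carries three different groups (indol-3-yl, pyridazinyl and the alkynyl chain), which must be assembled from an unstable 3-aminoindole or by C–N coupling. A 3-halo-5-prenylpyridazine also has to be made regioselectively. That comes to roughly eight steps before the key step.
- Comparison: the chosen plan builds N1' into a stable indole from the first step and reaches its key step in four and two steps.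

Key step: step 7

Remark: 4, 7, 9 (as a solution in THF) and 10 are taken as purchasable; 7 is handled in solution at or below room temperature.

## Route

Step 1
Reactants: 1 6-bromoindole; 2 3-methylbut-2-enylboronic acid pinacol ester
Product: 3 6-(3-methylbut-2-enyl)-1H-indole
Conditions: PdCl2(IPent)(3-chloropyridine) (IPent = 1,3-bis[2,6-di(pentan-3-yl)phenyl]imidazol-2-ylidene; 2 mol%), KOH (5 M aq), THF, 70 °C
Reagents that add atoms: none
Why: Suzuki–Miyaura coupling of a 3,3-disubstituted allylboronate; the very bulky carbene ligand on palladium steers reductive elimination to the primary (α) carbon of the allyl fragment, so the linear prenyl group and not the 1,1-dimethylallyl isomer should arrive at C6, and the free N–H is tolerated under aqueous hydroxide.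

Step 2
Reactants: 3 6-(3-methylbut-2-enyl)-1H-indole; 4 (bromoethynyl)triisopropylsilane
Product: 5 6-(3-methylbut-2-enyl)-1-[(triisopropylsilyl)ethynyl]indole
Conditions: CuSO4·5H2O (10 mol%), 1,10-phenanthroline (20 mol%), K3PO4, toluene, 85 °C
Reagents that add atoms: none
Why: Copper-catalysed N-alkynylation of an N–H azole with a bromoalkyne (ynamide-type C(sp)–N coupling); the indole N–H is about as acidic as the amide N–H bonds on which this coupling is routine, C3 is not attacked under basic non-electrophilic conditions, and the bulky silyl cap suppresses alkyne homocoupling.

Step 3
Reactants: 5 6-(3-methylbut-2-enyl)-1-[(triisopropylsilyl)ethynyl]indole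
Product: 6 1-ethynyl-6-(3-methylbut-2-enyl)indole
Conditions: Bu4NF, THF (wet), 0 °C
Reagents that add atoms: none
Why: Fluoride-induced protodesilylation of a silylalkyne; the N-ethynylindole is an ynamine tempered by the aromatic nitrogen, stable enough to isolate but used at once to avoid hydration.

Step 4
Reactants: 6 1-ethynyl-6-(3-methylbut-2-enyl)indole; 7 4-toluenesulfonyl azide
Product: 8 4-[6-(3-methylbut-2-enyl)indol-1-yl]-1-tosyl-1,2,3-triazole
Conditions: Cu(O2CC4H3S) (copper thiophene-2-carboxylate, 10 mol%), toluene, 0 °C to rt
Reagents that add atoms: none
Why: Copper-catalysed azide–alkyne cycloaddition with a sulfonyl azide; the copper acetylide pathway places tosyl on N1 and the indolyl group on C4, and the base-free carboxylate of monovalent copper at low temperature lets the 5-cuprated triazole be protonated before it can lose dinitrogen to a ketenimine.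

Step 5
Reactants: 9 (3-methoxyphenyl)magnesium bromide; 10 1-bromo-3-methylbut-2-ene
Product: 11 1-methoxy-3-(3-methylbut-2-enyl)benzene
Conditions: Li2CuCl4 (2 mol%), THF, 0 °C to rt
Reagents that add atoms: none
Why: Copper-catalysed coupling of an aryl Grignard reagent with an allylic bromide; substitution should occur at the unhindered primary carbon of 10 and not at its fully substituted γ-carbon, which gives the linear prenylarene.

Step 6
Reactants: 11 1-methoxy-3-(3-methylbut-2-enyl)benzene
Product: 12 1-methoxy-5-(3-methylbut-2-enyl)cyclohexa-1,4-diene
Conditions: Li, NH3 (l), t-BuOH, THF, −78 °C; then NH4Cl; neutral to basic work-up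
Reagents that add atoms: none
Why: Birch reduction; hydrogen is added at the ring carbon between the two substituents and at the carbon para to it, so methoxy and prenyl both stay on the two remaining double bonds. The isolated trisubstituted alkene is not reduced by solvated electrons, and tert-butanol present from the start keeps the amide concentration low so that the skipped alkenes should not migrate.

Step 7
Reactants: 8 4-[6-(3-methylbut-2-enyl)indol-1-yl]-1-tosyl-1,2,3-triazole; 12 1-methoxy-5-(3-methylbut-2-enyl)cyclohexa-1,4-diene
Product: 14 6-(3-methylbut-2-enyl)-3-[6-(3-methylbut-2-enyl)indol-1-yl]-1-tosyl-4,7-dihydroindole, via 7a-methoxy aminal 13 (not isolated)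
Conditions: Rh2(O2CC7H15)4 (dirhodium tetraoctanoate, 2 mol%), 12 (3 equiv), ClCH2CH2Cl, 70 °C, slow addition of 8; then pyridinium p-toluenesulfonate (cat.), rt
Reagents that add atoms: none
Why: Triazole 8 is in ring–chain equilibrium with its α-diazo N-tosylimine, which the dirhodium carboxylate (divalent rhodium) decomposes with loss of dinitrogen to an azavinyl carbene whose carbene carbon is the former triazole C4 and already carries N1' of the indole. The enol ether carbon C2 of 12, the most nucleophilic alkene carbon present, attacks this electrophilic carbon and forms C3–C3a, which leaves an oxocarbenium ion at C1 of 12 and a rhodium-bound azaenolate. The sulfonamide nitrogen then closes onto the oxocarbenium carbon (5-exo-trig, N1–C7a) and releases the catalyst to give the cis-fused aminal 13; overall this is the formal [3+2] transannulation of 1-sulfonyl-1,2,3-triazoles with alkyl enol ethers that is established for pyrrole synthesis. Loss of methanol across C3a–C7a, on heating or completed by the trace of pyridinium salt, aromatises the five-membered ring to the N-tosylpyrrole of 14. No stereocenter is kept, since the two centers of 13 are erased by the elimination. The step needs chemoselectivity for the enol ether over three trisubstituted alkenes, the indole π bond and the doubly allylic C–H bonds; this rests on the donor oxygen, which makes C1=C2 of 12 far more nucleophilic than any other site, while intramolecular capture by the attached indole would require a three- or four-membered ring and excess 12 with slow addition of 8 keeps the carbene from a second molecule of 8. It also needs one orientation, and the same polarisation (nucleophilic C2, electrophilic C1) makes C2 of 12 become C3a and C1 become C7a, so that the prenyl group ends at C6. The surviving C5=C6 alkene leaves 14 two hydrogens short of the indole.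

Step 8
Reactants: 14 6-(3-methylbut-2-enyl)-3-[6-(3-methylbut-2-enyl)indol-1-yl]-1-tosyl-4,7-dihydroindole
Product: 15 6-(3-methylbut-2-enyl)-3-[6-(3-methylbut-2-enyl)indol-1-yl]-1-tosylindole
Conditions: chloranil (tetrachloro-1,4-benzoquinone, 1.1 equiv), toluene, 60 °C
Reagents that add atoms: none
Why: Dehydrogenation of a 1,4-cyclohexadiene by a quinone; hydride abstraction from the C4 or C7 methylene followed by proton loss gives the benzene ring, and the gain in aromaticity should make this much faster than any oxidation of the prenyl groups or of the electron-poor N-tosylpyrrole.

Step 9
Reactants: 15 6-(3-methylbut-2-enyl)-3-[6-(3-methylbut-2-enyl)indol-1-yl]-1-tosylindole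
Product: 16 6-(3-methylbut-2-enyl)-3-[6-(3-methylbut-2-enyl)indol-1-yl]-1H-indole
Conditions: Mg (turnings), MeOH, rt, ultrasound; NH4Cl (aq) work-up
Reagents that add atoms: none
Why: Reductive cleavage of the N–S bond by electron transfer from magnesium in methanol; isolated alkenes and indole rings are not reduced, and the method avoids the N-methylation that alkoxide-mediated desulfonylation can cause.

## Compound list

1 | 6-bromoindole | Brc1ccc2cc[nH]c2c1 | starting material
2 | 3-methylbut-2-enylboronic acid pinacol ester | CC(C)=CCB1OC(C)(C)C(C)(C)O1 | starting material
3 | 6-(3-methylbut-2-enyl)-1H-indole | CC(C)=CCc1ccc2cc[nH]c2c1 | intermediate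
4 | (bromoethynyl)triisopropylsilane | CC(C)[Si](C#CBr)(C(C)C)C(C)C | starting material
5 | 6-(3-methylbut-2-enyl)-1-[(triisopropylsilyl)ethynyl]indole | CC(C)=CCc1ccc2ccn(C#C[Si](C(C)C)(C(C)C)C(C)C)c2c1 | intermediate
6 | 1-ethynyl-6-(3-methylbut-2-enyl)indole | C#Cn1ccc2ccc(CC=C(C)C)cc21 | intermediate
7 | 4-toluenesulfonyl azide | Cc1ccc(S(=O)(=O)N=[N+]=[N-])cc1 | starting material
8 | 4-[6-(3-methylbut-2-enyl)indol-1-yl]-1-tosyl-1,2,3-triazole | Cc1ccc(cc1)S(=O)(=O)n1cc(nn1)-n1ccc2ccc(CC=C(C)C)cc21 | intermediate
9 | (3-methoxyphenyl)magnesium bromide | COc1cccc([Mg]Br)c1 | starting material
10 | 1-bromo-3-methylbut-2-ene (prenyl bromide) | CC(C)=CCBr | starting material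
11 | 1-methoxy-3-(3-methylbut-2-enyl)benzene | COc1cccc(CC=C(C)C)c1 | intermediate
12 | 1-methoxy-5-(3-methylbut-2-enyl)cyclohexa-1,4-diene | COC1=CCC=C(CC=C(C)C)C1 | intermediate
13 | cis-7a-methoxy-6-(3-methylbut-2-enyl)-3-[6-(3-methylbut-2-enyl)indol-1-yl]-1-tosyl-3a,4,7,7a-tetrahydroindole (racemic, relative configuration drawn) | CO[C@]12CC(CC=C(C)C)=CC[C@H]1C(=CN2S(=O)(=O)c1ccc(C)cc1)n1ccc2ccc(CC=C(C)C)cc21 | intermediate
14 | 6-(3-methylbut-2-enyl)-3-[6-(3-methylbut-2-enyl)indol-1-yl]-1-tosyl-4,7-dihydroindole | CC(C)=CCC1=CCc2c(C1)n(S(=O)(=O)c1ccc(C)cc1)cc2-n1ccc2ccc(CC=C(C)C)cc21 | intermediate
15 | 6-(3-methylbut-2-enyl)-3-[6-(3-methylbut-2-enyl)indol-1-yl]-1-tosylindole | CC(C)=CCc1ccc2c(c1)n(S(=O)(=O)c1ccc(C)cc1)cc2-n1ccc2ccc(CC=C(C)C)cc21 | intermediate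
16 | 6-(3-methylbut-2-enyl)-3-[6-(3-methylbut-2-enyl)indol-1-yl]-1H-indole | CC(C)=CCc1ccc2c(-n3ccc4ccc(CC=C(C)C)cc43)c[nH]c2c1 | target

## Step count and risks

Total step count: 9. Longest linear sequence: 7 steps (steps 1, 2, 3, 4, 7, 8, 9). The two-step branch (steps 5 and 6) joins at step 7.

**Step 7 (key step).** The carbene may be diverted from the enol ether. Possible diversions are hydride abstraction or C–H insertion at the doubly allylic methylenes of 12, cyclopropanation of a trisubstituted alkene, and attack on the indole ring of a second molecule of 8. The dienol ether may also be hydrolysed or isomerised by adventitious acid before it reacts. Fallback: give up the annulation and make the N1'–C3 bond by copper-catalysed N-arylation, setting out from 3. Iodination at C3 (I2, KOH, DMF) would give 3-iodo-6-(3-methylbut-2-enyl)-1H-indole F1. N-Tosylation (NaH, TsCl, THF) would give 3-iodo-6-(3-methylbut-2-enyl)-1-tosylindole F2. Ullmann–Goldberg coupling of F2 with a second portion of 3 (CuI, trans-N,N'-dimethylcyclohexane-1,2-diamine, K3PO4, toluene, 110 °C) would then give 15, where the route is rejoined before step 9.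

**Step 6.** Amide base formed during the reduction may move the prenyl double bond into conjugation with the ring, after which it would be reduced. The skipped dienol ether may also isomerise or hydrolyse during work-up. Fallback: introduce the side-chain alkene only after the ring has been reduced, setting out from 9. Opening of oxirane by 9 (CuI cat., THF) would give 2-(3-methoxyphenyl)ethanol F3. Birch reduction (Li, NH3, t-BuOH) would give 2-(5-methoxycyclohexa-1,4-dien-1-yl)ethanol F4. Dess–Martin oxidation buffered with pyridine would give 2-(5-methoxycyclohexa-1,4-dien-1-yl)acetaldehyde F5. Wittig olefination with isopropylidenetriphenylphosphorane (from isopropyltriphenylphosphonium iodide and n-BuLi, THF, −78 °C) would give 12.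

**Step 4.** The donor nitrogen on the alkyne may speed up loss of dinitrogen from the 5-cuprated triazole, which leads through a ketenimine to acyclic sulfonamide products. The sulfonyl group of 8 may also be lost on silica. Fallback: separate the cycloaddition from the sulfonylation, setting out from 6. Copper-catalysed cycloaddition with azidotrimethylsilane (CuI, DMF/MeOH, 60 °C) would give 4-[6-(3-methylbut-2-enyl)indol-1-yl]-1H-1,2,3-triazole F6. Sulfonylation of F6 (TsCl, Et3N, CH2Cl2, −20 °C) would give 8. The point to watch is then sulfonylation at N2 in place of N1.

**Step 2.** The weakly acidic indole N–H may convert slowly while 4 is consumed by homocoupling. Fallback: build the ethynyl group from a two-carbon electrophile, setting out from 3. Reaction with trichloroethylene (K2CO3, DMF, 70 °C) would give (E)-1-(1,2-dichloroethenyl)-6-(3-methylbut-2-enyl)indole F7. Treatment of F7 with n-BuLi (2.2 equiv, THF, −78 °C; then NH4Cl aq) would eliminate chloride, exchange the second chlorine for lithium and, after protonation, give 6 directly. Compound 5 and step 3 are bypassed.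

**Step 1.** The allyl fragment may be transferred in part through its γ-carbon, which gives the 1,1-dimethylallyl isomer, and 2 may be lost by protodeboronation. Fallback: use an aryllithium and an SN2 alkylation, setting out from 1. N-Silylation (NaH, i-Pr3SiCl, THF) would give 6-bromo-1-(triisopropylsilyl)indole F8. Bromine–lithium exchange (t-BuLi, 2 equiv, THF, −78 °C) and alkylation with 10 would give 6-(3-methylbut-2-enyl)-1-(triisopropylsilyl)indole F9. Desilylation (Bu4NF, THF) would give 3.

## Further compounds

F1 | step 7 | 3-iodo-6-(3-methylbut-2-enyl)-1H-indole | CC(C)=CCc1ccc2c(I)c[nH]c2c1
F2 | step 7 | 3-iodo-6-(3-methylbut-2-enyl)-1-tosylindole | CC(C)=CCc1ccc2c(I)cn(S(=O)(=O)c3ccc(C)cc3)c2c1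
F3 | step 6 | 2-(3-methoxyphenyl)ethanol | COc1cccc(CCO)c1
F4 | step 6 | 2-(5-methoxycyclohexa-1,4-dien-1-yl)ethanol | COC1=CCC=C(CCO)C1
F5 | step 6 | 2-(5-methoxycyclohexa-1,4-dien-1-yl)acetaldehyde | COC1=CCC=C(CC=O)C1
F6 | step 4 | 4-[6-(3-methylbut-2-enyl)indol-1-yl]-1H-1,2,3-triazole | CC(C)=CCc1ccc2ccn(-c3c[nH]nn3)c2c1
F7 | step 2 | (E)-1-(1,2-dichloroethenyl)-6-(3-methylbut-2-enyl)indole | Cl/C=C(/Cl)n1ccc2ccc(CC=C(C)C)cc21
F8 | step 1 | 6-bromo-1-(triisopropylsilyl)indole | CC(C)[Si](C(C)C)(C(C)C)n1ccc2ccc(Br)cc21
F9 | step 1 | 6-(3-methylbut-2-enyl)-1-(triisopropylsilyl)indole | CC(C)=CCc1ccc2ccn([Si](C(C)C)(C(C)C)C(C)C)c2c1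
A1 | alternative 1 | 1-acetyl-6-(3-methylbut-2-enyl)-3-[6-(3-methylbut-2-enyl)indol-1-yl]indole | CC(=O)n1cc(-n2ccc3ccc(CC=C(C)C)cc32)c2ccc(CC=C(C)C)cc21
A2 | alternative 1 | 1-acetyl-6-(3-methylbut-2-enyl)indolin-3-one | CC(=O)N1CC(=O)c2ccc(CC=C(C)C)cc21
A3 | alternative 1 | 2-ethynyl-5-(3-methylbut-2-enyl)aniline | C#Cc1ccc(CC=C(C)C)cc1N
A4 | alternative 2 | ethyl 4-acetoxy-1-[6-(3-methylbut-2-enyl)-1-tosylindol-3-yl]indole-6-carboxylate | CCOC(=O)c1cc(OC(C)=O)c2ccn(-c3cn(S(=O)(=O)c4ccc(C)cc4)c4cc(CC=C(C)C)ccc34)c2c1
A5 | alternative 2 | (E)-3-(ethoxycarbonyl)-4-{1-[6-(3-methylbut-2-enyl)-1-tosylindol-3-yl]pyrrol-2-yl}but-3-enoic acid | CCOC(=O)/C(CC(=O)O)=C/c1cccn1-c1cn(S(=O)(=O)c2ccc(C)cc2)c2cc(CC=C(C)C)ccc12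
A6 | alternative 3 | 6-(3-methylbut-2-enyl)-1-[6-(3-methylbut-2-enyl)-1-tosylindol-3-yl]indoline | CC(C)=CCc1ccc2c(c1)N(c1cn(S(=O)(=O)c3ccc(C)cc3)c3cc(CC=C(C)C)ccc13)CC2
A7 | alternative 3 | N-(but-3-ynyl)-6-(3-methylbut-2-enyl)-N-[5-(3-methylbut-2-enyl)pyridazin-3-yl]-1-tosylindol-3-amine | C#CCCN(c1cc(CC=C(C)C)cnn1)c1cn(S(=O)(=O)c2ccc(C)cc2)c2cc(CC=C(C)C)ccc12
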